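**Strategy.** Ring B is disconnected at C5–C6 and C7–C8 (eremophilane numbering). Quaternary C5 links C4 of ring A to the C6=C7 bond of ring B, and C9=C10 is conjugated to the C8 carbonyl. Ring B is therefore the [4+2] adduct of a ring-A 1-alkoxydiene (C5=C10–C9=C8–O) and but-3-yn-2-one, whose acetyl group becomes C11. One cycloaddition closes ring B, sets quaternary C5 by bonding anti to the C4 methyl, and leaves C8 one oxidation below the dienone. The precursor is a cyclohexene with cis C1-OTBS, C3-OTES and C4-methyl groups and an (E)-2-ethoxyvinyl arm on C10, assembled by Suzuki coupling of a regiodefined enol triflate.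

Key step: step 8

Remarks
- Locants: monocyclic compounds carry their own ring numbering. Bicyclic compounds are named as decalins with eremophilane locants (ring A: C1–C5 and C10; ring B: C5–C10; C11 on C7). TBS = tert-butyldimethylsilyl, TES = triethylsilyl.
- Design remark: the dienol oxygen is capped as an ethyl ether, so the (E) geometry comes from a stereodefined boronate, the diene tolerates chromatography and Lewis acids, and C8 is unveiled oxidatively in step 10.
- Assumption: the sense of induction of the bisphosphine in step 2 is fixed by a test run, and the ligand antipode that gives the (5R) carbinol is used.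
- Assumption: 4-methoxy-2,3-dimethylphenol is taken as a catalogue compound.

Step 1
Reactants: 1 4-methoxy-2,3-dimethylphenol
Product: 2 4,4-dimethoxy-2,3-dimethylcyclohexa-2,5-dien-1-one
Conditions: PhI(OAc)2, MeOH, 0 °C
Reagents that add atoms: methanol, SMILES CO
Why: Oxidative dearomatisation of a para-methoxyphenol by a trivalent iodine reagent in methanol (quinone monoketal formation) is a standard reaction in which methanol adds at the methoxy-bearing carbon.

Step 2
Reactants: 2 4,4-dimethoxy-2,3-dimethylcyclohexa-2,5-dien-1-one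
Product: 4 (5R)-5-hydroxy-4,4-dimethoxy-2,3-dimethylcyclohex-2-en-1-one, via boronate 3 (not isolated)
Conditions: B2pin2, CuCl (cat.), NaOtBu (cat.), QuinoxP* (cat.), MeOH, THF, rt; then NaBO3·4H2O, THF/H2O, rt
Reagents that add atoms: sodium perborate tetrahydrate (NaBO3·4H2O), SMILES B(=O)O[O-].[Na+].O.O.O.O
Why: Copper-catalysed asymmetric conjugate borylation should occur only at the unhindered C5=C6 enone (the other enone is tetrasubstituted), the chiral bisphosphine setting C5, and perborate oxidation of the C–B bond proceeds with retention.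

Step 3
Reactants: 4 (5R)-5-hydroxy-4,4-dimethoxy-2,3-dimethylcyclohex-2-en-1-one
Product: 5 (5R)-5-[(tert-butyldimethylsilyl)oxy]-4,4-dimethoxy-2,3-dimethylcyclohex-2-en-1-one
Conditions: TBSCl, imidazole, DMF, 0 °C to rt
Reagents that add atoms: tert-butyldimethylsilyl chloride, SMILES CC(C)(C)[Si](C)(C)Cl
Why: Silylation of a secondary alcohol under near-neutral conditions should avoid β-elimination and aromatisation of the β-oxy ketone.

Step 4
Reactants: 5 (5R)-5-[(tert-butyldimethylsilyl)oxy]-4,4-dimethoxy-2,3-dimethylcyclohex-2-en-1-one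
Product: 7 (4S,6R)-6-[(tert-butyldimethylsilyl)oxy]-4-hydroxy-2,3-dimethylcyclohex-2-en-1-one, via allylic alcohol 6 (not isolated)
Conditions: NaBH4, CeCl3·7H2O, MeOH, −78 °C; then oxalic acid, THF/H2O, 0 °C
Reagents that add atoms: water, SMILES O
Why: In this Luche reduction the hydride should attack the carbonyl 1,2 and anti to the C5 silyloxy group, as is usual for 5-substituted cyclohexenones, so the new carbinol (S) is cis to the OTBS group, and dilute acid then turns the allylic dimethyl ketal into the enone carbonyl without loss of the TBS ether.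

Step 5
Reactants: 7 (4S,6R)-6-[(tert-butyldimethylsilyl)oxy]-4-hydroxy-2,3-dimethylcyclohex-2-en-1-one
Product: 8 (4S,6R)-6-[(tert-butyldimethylsilyl)oxy]-2,3-dimethyl-4-[(triethylsilyl)oxy]cyclohex-2-en-1-one
Conditions: TESCl, imidazole, DMF, 0 °C
Reagents that add atoms: chlorotriethylsilane, SMILES CC[Si](CC)(CC)Cl
Why: Silylation of the allylic alcohol installs a group that can later be removed in the presence of the TBS ether, which differentiates the C3 and C1 oxygens of the target.

Step 6
Reactants: 8 (4S,6R)-6-[(tert-butyldimethylsilyl)oxy]-2,3-dimethyl-4-[(triethylsilyl)oxy]cyclohex-2-en-1-one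
Product: 11 (3R,4S,6R)-6-[(tert-butyldimethylsilyl)oxy]-2,3-dimethyl-4-[(triethylsilyl)oxy]cyclohex-1-en-1-yl trifluoromethanesulfonate, via silyl enol ether 9 (not isolated), via lithium enolate 10 (not isolated)
Conditions: [(Ph3P)CuH]6 (cat.), PhMe2SiH, toluene, rt to 40 °C; then MeLi, THF, 0 °C; PhNTf2, −78 °C to rt
Reagents that add atoms: N-phenylbis(trifluoromethanesulfonimide), SMILES O=S(=O)(N(c1ccccc1)S(=O)(=O)C(F)(F)F)C(F)(F)F
Why: Copper hydride conjugate reduction (1,4-hydrosilylation) should deliver hydride to the β-carbon from the face opposite the two cis silyloxy groups, so the C3 methyl ends cis to them (3R), and the silyl enol ether, the lithium enolate released by MeLi and its O-triflation all keep the double bond at C1=C2 (regiospecific enolate trapping).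

Step 7
Reactants: 11 (3R,4S,6R)-6-[(tert-butyldimethylsilyl)oxy]-2,3-dimethyl-4-[(triethylsilyl)oxy]cyclohex-1-en-1-yl trifluoromethanesulfonate; 12 2-[(E)-2-ethoxyethenyl]-4,4,5,5-tetramethyl-1,3,2-dioxaborolane
Product: 13 (3R,4S,6R)-6-[(tert-butyldimethylsilyl)oxy]-1-[(E)-2-ethoxyethenyl]-2,3-dimethyl-4-[(triethylsilyl)oxy]cyclohex-1-ene
Conditions: Pd(PPh3)4 (cat.), K3PO4, dioxane/H2O, 70 °C
Reagents that add atoms: none
Why: Suzuki–Miyaura coupling of an alkenyl triflate with a geometrically defined alkenylboronate proceeds with retention at both partners, so the (E)-1-ethoxydiene should form with the tetrasubstituted ring double bond fixed and the silyl ethers untouched.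

Step 8
Reactants: 13 (3R,4S,6R)-6-[(tert-butyldimethylsilyl)oxy]-1-[(E)-2-ethoxyethenyl]-2,3-dimethyl-4-[(triethylsilyl)oxy]cyclohex-1-ene; 14 but-3-yn-2-one
Product: 15 (1R,3S,4R,5R,8S)-7-acetyl-1-[(tert-butyldimethylsilyl)oxy]-8-ethoxy-4,5-dimethyl-3-[(triethylsilyl)oxy]decalin-6,9-diene
Conditions: but-3-yn-2-one (excess), BHT (cat.), toluene, 90 °C, sealed tube
Reagents that add atoms: none
Why: A concerted, asynchronous normal-electron-demand [4+2] cycloaddition (Diels–Alder reaction) joins the HOMO of the 1-ethoxydiene to the LUMO of the ynone, the C5–C6 bond leading. The closest known reaction type is the cycloaddition of 1-alkoxy- or 1-siloxy-1,3-dienes, and of 2-methyl-1-vinylcyclohexenes, with alkynyl ketones and esters to give 1,4-cyclohexadienes. Ring B is closed by intermolecular [4+2] annulation onto the C5=C10–C9=C8 diene, forming C5–C6 and C7–C8 together. Quaternary C5 is set by the ring-A substituents: the pseudoaxial C4 methyl and the C1 and C3 silyloxy groups cover one face, so the alkyne should bond to the other and the C5 methyl ends cis to the C4 methyl, while C8 follows from suprafacial addition to the (E)-enol ether (8S, erased in step 10). The step needs regio- and face selectivity: the ethoxy donor makes C5 the nucleophilic terminus, which pairs with the unsubstituted β-carbon of the ynone, and the one-sided substitution of ring A supplies the facial bias. Quaternary C5 blocks aromatisation of the 1,4-diene.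

Step 9
Reactants: 15 (1R,3S,4R,5R,8S)-7-acetyl-1-[(tert-butyldimethylsilyl)oxy]-8-ethoxy-4,5-dimethyl-3-[(triethylsilyl)oxy]decalin-6,9-diene
Product: 16 (1R,3S,4R,5R,8S)-1-[(tert-butyldimethylsilyl)oxy]-8-ethoxy-7-(2-hydroxypropan-2-yl)-4,5-dimethyl-3-[(triethylsilyl)oxy]decalin-6,9-diene
Conditions: MeLi, CeCl3, THF, −78 °C
Reagents that add atoms: methyllithium, SMILES [Li]C
Why: Organocerium 1,2-addition to the conjugated methyl ketone should proceed without enolisation or 1,4-addition (C6 is neopentylic), and it creates the C11 carbinol without a new stereocentre.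

Step 10
Reactants: 16 (1R,3S,4R,5R,8S)-1-[(tert-butyldimethylsilyl)oxy]-8-ethoxy-7-(2-hydroxypropan-2-yl)-4,5-dimethyl-3-[(triethylsilyl)oxy]decalin-6,9-diene
Product: 17 (1R,3S,4R,5R)-1-[(tert-butyldimethylsilyl)oxy]-7-(2-hydroxypropan-2-yl)-4,5-dimethyl-3-[(triethylsilyl)oxy]decalin-6,9-dien-8-one
Conditions: DDQ, CH2Cl2/pH 7 buffer, 0 °C
Reagents that add atoms: water, SMILES O
Why: In this DDQ oxidation of an allylic ether, hydride abstraction from the doubly allylic, oxygen-bearing C8–H should give a stabilised alkoxydienyl cation that water converts into the cross-conjugated dienone with loss of ethanol, and quaternary C5 rules out aromatisation.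

Step 11
Reactants: 17 (1R,3S,4R,5R)-1-[(tert-butyldimethylsilyl)oxy]-7-(2-hydroxypropan-2-yl)-4,5-dimethyl-3-[(triethylsilyl)oxy]decalin-6,9-dien-8-one
Product: 18 (1R,3S,4R,5R)-1-[(tert-butyldimethylsilyl)oxy]-3-hydroxy-7-(2-hydroxypropan-2-yl)-4,5-dimethyldecalin-6,9-dien-8-one
Conditions: HF·pyridine, pyridine, THF, 0 °C
Reagents that add atoms: none
Why: Buffered fluoride desilylation cleaves a secondary TES ether much faster than a secondary TBS ether, so only the C3 hydroxyl should be freed.

Step 12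
Reactants: 18 (1R,3S,4R,5R)-1-[(tert-butyldimethylsilyl)oxy]-3-hydroxy-7-(2-hydroxypropan-2-yl)-4,5-dimethyldecalin-6,9-dien-8-one; 19 angelic acid [(Z)-2-methylbut-2-enoic acid]
Product: 21 (1R,3S,4R,5R)-1-[(tert-butyldimethylsilyl)oxy]-7-(2-hydroxypropan-2-yl)-4,5-dimethyl-8-oxodecalin-6,9-dien-3-yl (Z)-2-methylbut-2-enoate, via mixed anhydride 20 (not isolated)
Conditions: 19, 2,4,6-trichlorobenzoyl chloride, Et3N, toluene, rt; then 18, toluene, 80 °C
Reagents that add atoms: none
Why: Yamaguchi-type esterification through the 2,4,6-trichlorobenzoyl mixed anhydride without DMAP is the established way to form angelates without Z-to-E isomerisation, the tertiary C11 alcohol should not acylate, and C3 keeps its configuration.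

Step 13
Reactants: 21 (1R,3S,4R,5R)-1-[(tert-butyldimethylsilyl)oxy]-7-(2-hydroxypropan-2-yl)-4,5-dimethyl-8-oxodecalin-6,9-dien-3-yl (Z)-2-methylbut-2-enoate
Product: 22 (1R,3S,4R,5R)-1-[(tert-butyldimethylsilyl)oxy]-7-(2-hydroperoxypropan-2-yl)-4,5-dimethyl-8-oxodecalin-6,9-dien-3-yl (Z)-2-methylbut-2-enoate
Conditions: 50% aq. H2O2 (excess), H2SO4 (cat.), THF, 0 °C
Reagents that add atoms: hydrogen peroxide, SMILES OO
Why: In this acid-catalysed perhydrolysis of a tertiary allylic alcohol (SN1), the C11 cation should be captured by hydrogen peroxide at its tertiary terminus and not at neopentylic C6, and any TBS loss is harmless because step 14 removes that group.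

Step 14
Reactants: 22 (1R,3S,4R,5R)-1-[(tert-butyldimethylsilyl)oxy]-7-(2-hydroperoxypropan-2-yl)-4,5-dimethyl-8-oxodecalin-6,9-dien-3-yl (Z)-2-methylbut-2-enoate
Product: 23 (1R,3S,4R,5R)-7-(2-hydroperoxypropan-2-yl)-1-hydroxy-4,5-dimethyl-8-oxodecalin-6,9-dien-3-yl (Z)-2-methylbut-2-enoate
Conditions: HF·pyridine, THF, 0 °C to rt
Reagents that add atoms: none
Why: Fluoride desilylation of the allylic TBS ether under mildly acidic, non-nucleophilic conditions should be tolerated by the hydroperoxide, the angelate and the dienone, and touches no stereocentre.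

**Compound list**

1 | 4-methoxy-2,3-dimethylphenol | COc1ccc(O)c(C)c1C | starting material
2 | 4,4-dimethoxy-2,3-dimethylcyclohexa-2,5-dien-1-one | O=C1C=CC(OC)(OC)C(C)=C1C | intermediate
3 | (5R)-4,4-dimethoxy-2,3-dimethyl-5-(4,4,5,5-tetramethyl-1,3,2-dioxaborolan-2-yl)cyclohex-2-en-1-one | O=C1C[C@@H](B2OC(C)(C)C(C)(C)O2)C(OC)(OC)C(C)=C1C | intermediate
4 | (5R)-5-hydroxy-4,4-dimethoxy-2,3-dimethylcyclohex-2-en-1-one | O=C1C[C@@H](O)C(OC)(OC)C(C)=C1C | intermediate
5 | (5R)-5-[(tert-butyldimethylsilyl)oxy]-4,4-dimethoxy-2,3-dimethylcyclohex-2-en-1-one | O=C1C[C@@H](O[Si](C)(C)C(C)(C)C)C(OC)(OC)C(C)=C1C | intermediate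
6 | (1S,5R)-5-[(tert-butyldimethylsilyl)oxy]-4,4-dimethoxy-2,3-dimethylcyclohex-2-en-1-ol | O[C@H]1C[C@@H](O[Si](C)(C)C(C)(C)C)C(OC)(OC)C(C)=C1C | intermediate
7 | (4S,6R)-6-[(tert-butyldimethylsilyl)oxy]-4-hydroxy-2,3-dimethylcyclohex-2-en-1-one | O[C@H]1C[C@@H](O[Si](C)(C)C(C)(C)C)C(=O)C(C)=C1C | intermediate
8 | (4S,6R)-6-[(tert-butyldimethylsilyl)oxy]-2,3-dimethyl-4-[(triethylsilyl)oxy]cyclohex-2-en-1-one | CC[Si](CC)(CC)O[C@H]1C[C@@H](O[Si](C)(C)C(C)(C)C)C(=O)C(C)=C1C | intermediate
9 | (3R,4S,6R)-6-[(tert-butyldimethylsilyl)oxy]-1-{[dimethyl(phenyl)silyl]oxy}-2,3-dimethyl-4-[(triethylsilyl)oxy]cyclohex-1-ene | CC[Si](CC)(CC)O[C@H]1C[C@@H](O[Si](C)(C)C(C)(C)C)C(O[Si](C)(C)c2ccccc2)=C(C)[C@H]1C | intermediate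
10 | lithium (3R,4S,6R)-6-[(tert-butyldimethylsilyl)oxy]-2,3-dimethyl-4-[(triethylsilyl)oxy]cyclohex-1-en-1-olate | CC[Si](CC)(CC)O[C@H]1C[C@@H](O[Si](C)(C)C(C)(C)C)C(O[Li])=C(C)[C@H]1C | intermediate
11 | (3R,4S,6R)-6-[(tert-butyldimethylsilyl)oxy]-2,3-dimethyl-4-[(triethylsilyl)oxy]cyclohex-1-en-1-yl trifluoromethanesulfonate | CC[Si](CC)(CC)O[C@H]1C[C@@H](O[Si](C)(C)C(C)(C)C)C(OS(=O)(=O)C(F)(F)F)=C(C)[C@H]1C | intermediate
12 | 2-[(E)-2-ethoxyethenyl]-4,4,5,5-tetramethyl-1,3,2-dioxaborolane | CCO/C=C/B1OC(C)(C)C(C)(C)O1 | starting material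
13 | (3R,4S,6R)-6-[(tert-butyldimethylsilyl)oxy]-1-[(E)-2-ethoxyethenyl]-2,3-dimethyl-4-[(triethylsilyl)oxy]cyclohex-1-ene | CC[Si](CC)(CC)O[C@H]1C[C@@H](O[Si](C)(C)C(C)(C)C)C(/C=C/OCC)=C(C)[C@H]1C | intermediate
14 | but-3-yn-2-one | CC(=O)C#C | starting material
15 | (1R,3S,4R,5R,8S)-7-acetyl-1-[(tert-butyldimethylsilyl)oxy]-8-ethoxy-4,5-dimethyl-3-[(triethylsilyl)oxy]decalin-6,9-diene | CC[Si](CC)(CC)O[C@H]1C[C@@H](O[Si](C)(C)C(C)(C)C)C2=C[C@H](OCC)C(C(C)=O)=C[C@]2(C)[C@H]1C | intermediate
16 | (1R,3S,4R,5R,8S)-1-[(tert-butyldimethylsilyl)oxy]-8-ethoxy-7-(2-hydroxypropan-2-yl)-4,5-dimethyl-3-[(triethylsilyl)oxy]decalin-6,9-diene | CC[Si](CC)(CC)O[C@H]1C[C@@H](O[Si](C)(C)C(C)(C)C)C2=C[C@H](OCC)C(C(C)(C)O)=C[C@]2(C)[C@H]1C | intermediate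
17 | (1R,3S,4R,5R)-1-[(tert-butyldimethylsilyl)oxy]-7-(2-hydroxypropan-2-yl)-4,5-dimethyl-3-[(triethylsilyl)oxy]decalin-6,9-dien-8-one | CC[Si](CC)(CC)O[C@H]1C[C@@H](O[Si](C)(C)C(C)(C)C)C2=CC(=O)C(C(C)(C)O)=C[C@]2(C)[C@H]1C | intermediate
18 | (1R,3S,4R,5R)-1-[(tert-butyldimethylsilyl)oxy]-3-hydroxy-7-(2-hydroxypropan-2-yl)-4,5-dimethyldecalin-6,9-dien-8-one | O[C@H]1C[C@@H](O[Si](C)(C)C(C)(C)C)C2=CC(=O)C(C(C)(C)O)=C[C@]2(C)[C@H]1C | intermediate
19 | angelic acid [(Z)-2-methylbut-2-enoic acid] | C/C=C(/C)C(=O)O | starting material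
20 | (Z)-2-methylbut-2-enoic 2,4,6-trichlorobenzoic anhydride | C/C=C(/C)C(=O)OC(=O)c1c(Cl)cc(Cl)cc1Cl | intermediate
21 | (1R,3S,4R,5R)-1-[(tert-butyldimethylsilyl)oxy]-7-(2-hydroxypropan-2-yl)-4,5-dimethyl-8-oxodecalin-6,9-dien-3-yl (Z)-2-methylbut-2-enoate | C/C=C(/C)C(=O)O[C@H]1C[C@@H](O[Si](C)(C)C(C)(C)C)C2=CC(=O)C(C(C)(C)O)=C[C@]2(C)[C@H]1C | intermediate
22 | (1R,3S,4R,5R)-1-[(tert-butyldimethylsilyl)oxy]-7-(2-hydroperoxypropan-2-yl)-4,5-dimethyl-8-oxodecalin-6,9-dien-3-yl (Z)-2-methylbut-2-enoate | C/C=C(/C)C(=O)O[C@H]1C[C@@H](O[Si](C)(C)C(C)(C)C)C2=CC(=O)C(C(C)(C)OO)=C[C@]2(C)[C@H]1C | intermediate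
23 | (1R,3S,4R,5R)-7-(2-hydroperoxypropan-2-yl)-1-hydroxy-4,5-dimethyl-8-oxodecalin-6,9-dien-3-yl (Z)-2-methylbut-2-enoate (CNP0300636.1) | C/C=C(/C)C(=O)O[C@H]1C[C@@H](O)C2=CC(=O)C(C(C)(C)OO)=C[C@]2(C)[C@H]1C | target

**Step count and risks**

Total steps: 14. Longest linear sequence: 14 steps (1 to 23).

Steps most likely to fail:

1. Step 8 (key cycloaddition). Bond formation at the fully substituted diene terminus may be slower than polymerisation of the ynone, or than a 1,5-hydrogen shift from the C5 methyl group into the diene, so that little adduct forms. The fallback sets out from diene 13 and uses methyl propiolate with EtAlCl2 in CH2Cl2 at low temperature. The ethyl dienyl ether tolerates the Lewis acid, and this ester can also be heated well beyond what the ynone survives. The same regio- and face control should give the methyl ester adduct F1, in which C11 is an ester carbon. Excess MeMgBr with CeCl3 then adds twice and should give tertiary alcohol 16, where the route is rejoined without an extra step.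

2. Step 13 (perhydrolysis). Ionisation at C11 is slowed by the neighbouring enone, so acid-driven side reactions may overtake peroxide capture: isomerisation of the angelate, capture at C6 with allylic transposition, or dienone–phenol rearrangement. The fallback sets out from angelate 21. Dehydration with methyl N-(triethylammoniosulfonyl)carbamate in benzene should give the isopropenyl trienone F2. A Mukaiyama–Isayama hydrosilylperoxidation (Co(thd)2, thd = 2,2,6,6-tetramethylheptane-3,5-dionate; O2; Et3SiH; 1,2-dichloroethane) should then place the peroxide at the tertiary carbon as the triethylsilyl peroxide F3. Hydrogen-atom transfer to the terminal CH2 of the 1,1-disubstituted alkene is expected to be faster than to the trisubstituted enoate or the enone. HF·pyridine then cleaves the peroxysilyl and TBS groups together and should give target 23 directly.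

3. Step 6 (conjugate reduction and triflation). Hydride transfer to the tetrasubstituted enone may be slow, which would allow 1,2-reduction or erode facial control, and the enolate may be triflated incompletely. The fallback sets out from enone 8. Heterogeneous hydrogenation (H2, Pd/C, EtOAc) should add hydrogen to the face opposite both silyloxy groups and give the all-cis saturated ketone F4. Kinetic deprotonation with KN(SiMe3)2 in THF at −78 °C is expected to remove the C2 hydrogen and not the hydrogen on the oxygen-bearing C6. Trapping with PhNTf2 should then give enol triflate 11, where the route is rejoined.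

Further compounds
F1 | step 8 | methyl (1R,3S,4R,5R,8S)-1-[(tert-butyldimethylsilyl)oxy]-8-ethoxy-4,5-dimethyl-3-[(triethylsilyl)oxy]decalin-6,9-diene-7-carboxylate | CC[Si](CC)(CC)O[C@H]1C[C@@H](O[Si](C)(C)C(C)(C)C)C2=C[C@H](OCC)C(C(=O)OC)=C[C@]2(C)[C@H]1C
F2 | step 13 | (1R,3S,4R,5R)-1-[(tert-butyldimethylsilyl)oxy]-4,5-dimethyl-8-oxo-7-(prop-1-en-2-yl)decalin-6,9-dien-3-yl (Z)-2-methylbut-2-enoate | C/C=C(/C)C(=O)O[C@H]1C[C@@H](O[Si](C)(C)C(C)(C)C)C2=CC(=O)C(C(C)=C)=C[C@]2(C)[C@H]1C
F3 | step 13 | (1R,3S,4R,5R)-1-[(tert-butyldimethylsilyl)oxy]-4,5-dimethyl-8-oxo-7-{2-[(triethylsilyl)peroxy]propan-2-yl}decalin-6,9-dien-3-yl (Z)-2-methylbut-2-enoate | C/C=C(/C)C(=O)O[C@H]1C[C@@H](O[Si](C)(C)C(C)(C)C)C2=CC(=O)C(C(C)(C)OO[Si](CC)(CC)CC)=C[C@]2(C)[C@H]1C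
F4 | step 6 | (2S,3R,4S,6R)-6-[(tert-butyldimethylsilyl)oxy]-2,3-dimethyl-4-[(triethylsilyl)oxy]cyclohexan-1-one | CC[Si](CC)(CC)O[C@H]1C[C@@H](O[Si](C)(C)C(C)(C)C)C(=O)[C@@H](C)[C@H]1C
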